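**Retrosynthetic overview**
1. The strategy rests on C6 of the pyrrolo[2,3-c]azepin-8-one, a lone CH2 between lactam N7 and C5. C5 ends the C4=C5 alkene, and C4 carries both the pyrrole (C3a) and the imidazole (C4'), so a C4 cation is doubly stabilised. C6 is taken out as formaldehyde (bonds N7–C6 and C6–C5), leaving a primary carboxamide on C8 and a 1,1-diheteroarylethylene.
2. The 1,1-diheteroarylethylene is cut at C3a–C4 by a Barluenga coupling of a 3-iodo-4,5-dibromopyrrole-2-carboxylate with the tosylhydrazone of a 4-acetyl-2-acetamidoimidazole. Both bromines sit on the pyrrole from the start, because neither the alkene nor the imidazole C5'–H would survive a later electrophilic bromination; iodine marks C3 for palladium.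
3. Ring order: the imidazole is built first (bromodiketone plus N-acetylguanidine), the pyrrole is bought, and the azepinone is closed last by the 7-endo aza-Prins step. The N-acetyl cap is removed in the final step.

Key step: step 10

Assumption: the target has no stereogenic centre and its only C=C bond (C4=C5) lies in the seven-membered ring, so the achiral compound itself is the "single enantiomer" and no stereocontrol is needed. SEM = [2-(trimethylsilyl)ethoxy]methyl.

**Route**

Step 1
Reactants: 1 butane-2,3-dione
Product: 2 1-bromobutane-2,3-dione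
Conditions: Br2 (0.5 equiv), CHCl3, 55 °C, slow addition; fractional distillation
Reagents that add atoms: bromine, BrBr
Why: Acid-catalysed α-bromination of a ketone through its enol; the excess of dione should keep the 1,4-dibromide low.

Step 2
Reactants: 2 1-bromobutane-2,3-dione; 3 N-acetylguanidine
Product: 4 N-(4-acetyl-1H-imidazol-2-yl)acetamide
Conditions: 3 (3 equiv), DMF, 0 °C to rt, 48 h
Reagents that add atoms: none
Why: α-Haloketone/acylguanidine imidazole synthesis (SN2 at CH2Br, 5-exo addition of the second nitrogen to the adjacent carbonyl, dehydration), which leaves the distal carbonyl as the 4-acetyl group, as in Hantzsch-type condensations of this bromodiketone.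

Step 3
Reactants: 4 N-(4-acetyl-1H-imidazol-2-yl)acetamide
Product: 5 N-(4-acetyl-1-SEM-1H-imidazol-2-yl)acetamide
Conditions: NaH (1.05 equiv), SEMCl (1.05 equiv), THF–DMF, 0 °C to rt
Reagents that add atoms: 2-(trimethylsilyl)ethoxymethyl chloride, C[Si](C)(C)CCOCCl
Why: N-Alkylation of the imidazolide at the ring nitrogen remote from the acetyl group; a minor N3 isomer would converge after step 9.

Step 4
Reactants: 5 N-(4-acetyl-1-SEM-1H-imidazol-2-yl)acetamide
Product: 6 N-[4-{(1E)-1-[2-(4-methylbenzenesulfonyl)hydrazinylidene]ethyl}-1-SEM-1H-imidazol-2-yl]acetamide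
Conditions: TsNHNH2 (1.1 equiv), MeOH, 60 °C
Reagents that add atoms: p-toluenesulfonohydrazide, Cc1ccc(cc1)S(=O)(=O)NN
Why: Condensation of a methyl ketone with a sulfonyl hydrazide to the tosylhydrazone; the C=N geometry is of no consequence.

Step 5
Reactants: 7 methyl 4,5-dibromo-1H-pyrrole-2-carboxylate
Product: 8 methyl 4,5-dibromo-3-iodo-1H-pyrrole-2-carboxylate
Conditions: NIS (1.2 equiv), TFA–CH2Cl2 (1:4), 0 °C to rt, dark
Reagents that add atoms: N-iodosuccinimide, O=C1CCC(=O)N1I
Why: Electrophilic aromatic iodination at C3, the only free ring position, in line with the exhaustive halogenation of pyrrole-2-carboxylates.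

Step 6
Reactants: 8 methyl 4,5-dibromo-3-iodo-1H-pyrrole-2-carboxylate
Product: 9 methyl 4,5-dibromo-3-iodo-1-SEM-1H-pyrrole-2-carboxylate
Conditions: NaH (1.1 equiv), SEMCl (1.1 equiv), DMF, 0 °C to rt
Reagents that add atoms: 2-(trimethylsilyl)ethoxymethyl chloride, C[Si](C)(C)CCOCCl
Why: N-Alkylation of the acidic pyrrole N–H, which removes the pyrrolide-forming proton before the basic palladium coupling.

Step 7
Reactants: 9 methyl 4,5-dibromo-3-iodo-1-SEM-1H-pyrrole-2-carboxylate; 6 tosylhydrazone of step 4
Product: 11 methyl 3-[1-(2-acetamido-1-SEM-1H-imidazol-4-yl)ethenyl]-4,5-dibromo-1-SEM-1H-pyrrole-2-carboxylate, via N-[4-(1-diazoethyl)-1-SEM-1H-imidazol-2-yl]acetamide 10 (not isolated)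
Conditions: 6 (1.2 equiv), Pd2(dba)3 (2.5 mol%), XPhos (10 mol%), LiOtBu (3.3 equiv), 1,4-dioxane, 80 °C
Reagents that add atoms: none
Why: Barluenga cross-coupling, in which base turns 6 into diazo compound 10, Pd(0) inserts into C–I in preference to the two C–Br bonds, and carbene migratory insertion followed by β-hydride elimination from the methyl group (the only β-hydrogens) gives the 1,1-diheteroarylethylene.

Step 8
Reactants: 11 alkene ester of step 7
Product: 12 3-[1-(2-acetamido-1-SEM-1H-imidazol-4-yl)ethenyl]-4,5-dibromo-1-SEM-1H-pyrrole-2-carboxamide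
Conditions: AlMe3 (5 equiv), NH4Cl (5 equiv), toluene, 0 to 50 °C; Rochelle salt work-up
Reagents that add atoms: ammonium chloride, [NH4+].[Cl-]
Why: Weinreb aminolysis of the ester by the aluminium amide MeAl(Cl)NH2, a non-protic method that should not ionise the acid-labile alkene; partial loss of SEM here would be harmless.

Step 9
Reactants: 12 bis-SEM carboxamide of step 8
Product: 13 3-[1-(2-acetamido-1H-imidazol-4-yl)ethenyl]-4,5-dibromo-1H-pyrrole-2-carboxamide
Conditions: TBAF (6 equiv), ethylenediamine (4 equiv), THF, 65 °C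
Reagents that add atoms: none
Why: Fluoride-induced fragmentation of both N-SEM groups under basic conditions that leave the alkene, the primary amide, the acetamide and the bromides untouched; the diamine traps the released formaldehyde.

Step 10
Reactants: 13 alkene carboxamide of step 9; 14 formaldehyde (used as paraformaldehyde)
Product: 16 N-acetylstevensine, N-[4-(2,3-dibromo-8-oxo-1,6,7,8-tetrahydropyrrolo[2,3-c]azepin-4-yl)-1H-imidazol-2-yl]acetamide, via 3-[1-(2-acetamido-1H-imidazol-4-yl)ethenyl]-4,5-dibromo-N-(hydroxymethyl)-1H-pyrrole-2-carboxamide 15 (not isolated)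
Conditions: (CH2O)n (1.5 equiv), TFA–ClCH2CH2Cl (1:4), anhydrous, 50 °C; then NH3/MeOH, rt
Reagents that add atoms: none
Why: Proposed new method: the amide is hydroxymethylated to 15, TFA ionises it to the N-acyliminium ion (N7=C6H2+), the terminal alkene carbon C5 attacks C6, and the tertiary C4 cation (an azafulvenium ion delocalised onto pyrrole N1 and the acetamidoimidazole) loses a C5 proton to give the ring C4=C5 alkene, the only alkene it can form. The closest known reaction type is the intramolecular amidoalkylation of alkenes by N-acyliminium ions made from an amide, formaldehyde and acid (aza-Prins/Tscherniac–Einhorn type); a primary heteroaryl carboxamide closing onto a 1,1-diheteroarylethylene has not been shown. The azepinone closes in the 7-endo-trig mode and no stereocentre is formed. The step needs C–C bond formation at C5 and not reaction at nitrogen or at the imidazole C5'–H: N-CH2OH groups, aminals and methylene-bis-amides at N1, N7 and the imidazole re-ionise in acid, the imidazole is protonated in TFA and so deactivated towards hydroxymethylation, and its C5' could reach C6 only through an eight-membered ring. If the alkene is protonated first, capture of the C4 cation by the amide (five-membered lactam or iminolactone) should be reversible in anhydrous acid, and a Prins-first pathway (allylic alcohol, ionisation, capture by N7 at C6) leads to the same product.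

Step 11
Reactants: 16 N-acetylstevensine
Product: 17 stevensine, 4-(2-amino-1H-imidazol-5-yl)-2,3-dibromo-6,7-dihydropyrrolo[2,3-c]azepin-8(1H)-one
Conditions: HCl (1.25 M in MeOH), 65 °C; then aq. NaHCO3
Reagents that add atoms: none
Why: Acid-catalysed methanolysis of the acylguanidine-type N-acetyl group, under conditions to which the conjugated lactam, the ring alkene and the bromopyrrole should be stable.

**Compound list**
1 | butane-2,3-dione | CC(=O)C(C)=O | starting material
2 | 1-bromobutane-2,3-dione | CC(=O)C(=O)CBr | intermediate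
3 | N-acetylguanidine | CC(=O)NC(N)=N | starting material
4 | N-(4-acetyl-1H-imidazol-2-yl)acetamide | CC(=O)Nc1nc(C(C)=O)c[nH]1 | intermediate
5 | N-(4-acetyl-1-SEM-1H-imidazol-2-yl)acetamide | CC(=O)Nc1nc(C(C)=O)cn1COCC[Si](C)(C)C | intermediate
6 | N-[4-{(1E)-1-[2-(4-methylbenzenesulfonyl)hydrazinylidene]ethyl}-1-SEM-1H-imidazol-2-yl]acetamide | C/C(=N\NS(=O)(=O)c1ccc(C)cc1)c1cn(COCC[Si](C)(C)C)c(NC(C)=O)n1 | intermediate
7 | methyl 4,5-dibromo-1H-pyrrole-2-carboxylate | COC(=O)c1cc(Br)c(Br)[nH]1 | starting material
8 | methyl 4,5-dibromo-3-iodo-1H-pyrrole-2-carboxylate | COC(=O)c1[nH]c(Br)c(Br)c1I | intermediate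
9 | methyl 4,5-dibromo-3-iodo-1-SEM-1H-pyrrole-2-carboxylate | COC(=O)c1c(I)c(Br)c(Br)n1COCC[Si](C)(C)C | intermediate
10 | N-[4-(1-diazoethyl)-1-SEM-1H-imidazol-2-yl]acetamide (not isolated) | CC(=[N+]=[N-])c1cn(COCC[Si](C)(C)C)c(NC(C)=O)n1 | intermediate
11 | methyl 3-[1-(2-acetamido-1-SEM-1H-imidazol-4-yl)ethenyl]-4,5-dibromo-1-SEM-1H-pyrrole-2-carboxylate | COC(=O)c1c(C(=C)c2cn(COCC[Si](C)(C)C)c(NC(C)=O)n2)c(Br)c(Br)n1COCC[Si](C)(C)C | intermediate
12 | 3-[1-(2-acetamido-1-SEM-1H-imidazol-4-yl)ethenyl]-4,5-dibromo-1-SEM-1H-pyrrole-2-carboxamide | NC(=O)c1c(C(=C)c2cn(COCC[Si](C)(C)C)c(NC(C)=O)n2)c(Br)c(Br)n1COCC[Si](C)(C)C | intermediate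
13 | 3-[1-(2-acetamido-1H-imidazol-4-yl)ethenyl]-4,5-dibromo-1H-pyrrole-2-carboxamide | C=C(c1c[nH]c(NC(C)=O)n1)c1c(Br)c(Br)[nH]c1C(N)=O | intermediate
14 | formaldehyde (used as paraformaldehyde) | C=O | starting material
15 | 3-[1-(2-acetamido-1H-imidazol-4-yl)ethenyl]-4,5-dibromo-N-(hydroxymethyl)-1H-pyrrole-2-carboxamide (not isolated) | C=C(c1c[nH]c(NC(C)=O)n1)c1c(Br)c(Br)[nH]c1C(=O)NCO | intermediate
16 | N-acetylstevensine | CC(=O)Nc1nc(C2=CCNC(=O)c3[nH]c(Br)c(Br)c32)c[nH]1 | intermediate
17 | stevensine | Nc1ncc(C2=CCNC(=O)c3[nH]c(Br)c(Br)c32)[nH]1 | target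

**Step count**
Total: 11 steps. Longest linear sequence: 9 steps (1, 2, 3, 4, 7, 8, 9, 10, 11); steps 5 and 6 form the convergent pyrrole branch.

**Steps most likely to fail**

Step 10. The acyliminium ion may not reach the alkene terminus before the alkene is protonated. The amide then captures the C4 cation through N or O, and adventitious water hydrolyses the iminolactone with loss of ammonia; formaldehyde may also be used up by hydroxymethylation of the imidazole ring carbon. The fallback sets out from 11 and returns at 16, closing the same ring by known metathesis chemistry. Aminolysis of 11 with allylamine (AlMe3, toluene, 60 °C) should give methyl-free N-allyl amide, 3-[1-(2-acetamido-1-SEM-1H-imidazol-4-yl)ethenyl]-4,5-dibromo-N-(prop-2-en-1-yl)-1-SEM-1H-pyrrole-2-carboxamide F1. Ring-closing metathesis between the allyl terminus and the 1,1-disubstituted alkene (Hoveyda–Grubbs II, toluene, 80 °C, ethylene swept out) should give the bis-SEM derivative of N-acetylstevensine F2, provided the secondary amide populates the cisoid rotamer. TBAF/ethylenediamine in THF at 65 °C then gives 16.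

Step 7. Oxidative addition may also take place at the activated C5–Br bond, the doubly ortho-substituted C3–Pd species may couple slowly, and the diazo compound may then decay by azine formation or 1,2-hydride shift. The fallback sets out from 5 and 9 and returns at 11, replacing the carbene coupling by a Negishi coupling. Ketone 5 is converted (KHMDS 2.1 equiv, PhNTf2, THF, −78 °C) into 1-(2-acetamido-1-SEM-1H-imidazol-4-yl)ethenyl trifluoromethanesulfonate F3. Iodide 9 undergoes iodine-selective halogen–magnesium exchange (iPrMgCl·LiCl, THF, −40 °C) and transmetalation with ZnCl2 to [4,5-dibromo-2-(methoxycarbonyl)-1-SEM-1H-pyrrol-3-yl]zinc chloride F4. Coupling of F3 and F4 (Pd(PPh3)4, THF, 25–40 °C) should give 11.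

Step 2. The guanidine may condense with both carbonyl groups of the 1,2-diketone or close a six-membered ring onto the distal carbonyl, and the bromodiketone may self-condense under the basic conditions. The fallback sets out from 3 and returns at 5, using a bromoketoester that has only one ketone. Compound 3 and ethyl bromopyruvate (DMF, rt) should give ethyl 2-acetamido-1H-imidazole-4-carboxylate F5. NaH/SEMCl gives ethyl 2-acetamido-1-SEM-1H-imidazole-4-carboxylate F6. MeNH(OMe)·HCl with iPrMgCl (THF, −10 °C) gives 2-acetamido-N-methoxy-N-methyl-1-SEM-1H-imidazole-4-carboxamide F7. MeMgBr (THF, 0 °C, one extra equivalent for the NHAc proton) then gives ketone 5.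

**Further compounds**
F1 | step 10 | 3-[1-(2-acetamido-1-SEM-1H-imidazol-4-yl)ethenyl]-4,5-dibromo-N-(prop-2-en-1-yl)-1-SEM-1H-pyrrole-2-carboxamide | C=CCNC(=O)c1c(C(=C)c2cn(COCC[Si](C)(C)C)c(NC(C)=O)n2)c(Br)c(Br)n1COCC[Si](C)(C)C
F2 | step 10 | N-[4-(2,3-dibromo-8-oxo-1-SEM-1,6,7,8-tetrahydropyrrolo[2,3-c]azepin-4-yl)-1-SEM-1H-imidazol-2-yl]acetamide | CC(=O)Nc1nc(C2=CCNC(=O)c3n(COCC[Si](C)(C)C)c(Br)c(Br)c32)cn1COCC[Si](C)(C)C
F3 | step 7 | 1-(2-acetamido-1-SEM-1H-imidazol-4-yl)ethenyl trifluoromethanesulfonate | C=C(OS(=O)(=O)C(F)(F)F)c1cn(COCC[Si](C)(C)C)c(NC(C)=O)n1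
F4 | step 7 | [4,5-dibromo-2-(methoxycarbonyl)-1-SEM-1H-pyrrol-3-yl]zinc chloride | COC(=O)c1c([Zn]Cl)c(Br)c(Br)n1COCC[Si](C)(C)C
F5 | step 2 | ethyl 2-acetamido-1H-imidazole-4-carboxylate | CCOC(=O)c1c[nH]c(NC(C)=O)n1
F6 | step 2 | ethyl 2-acetamido-1-SEM-1H-imidazole-4-carboxylate | CCOC(=O)c1cn(COCC[Si](C)(C)C)c(NC(C)=O)n1
F7 | step 2 | 2-acetamido-N-methoxy-N-methyl-1-SEM-1H-imidazole-4-carboxamide | CON(C)C(=O)c1cn(COCC[Si](C)(C)C)c(NC(C)=O)n1
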